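**Retrosynthetic overview**
- The target comes from 5-[14-(3,5-dimethoxyphenyl)tetradecyl]benzene-1,3-diol by thiolate cleavage of one of two equivalent OMe groups. That diol comes from its dibenzyl ether by hydrogenolysis.
- Key disconnection: both benzylic bonds (C1–C2 and C13–C14 of the chain) are cut at once. Each ArCHO carbon becomes a traceless benzyl-carbanion equivalent through its NH2-hydrazone (N2 is lost) and is joined to a C–Br carbon of 1,12-dibromododecane, so two electrophilic carbons are coupled.
- Carbon count: 1 + 12 + 1 = C14, from two aldehydes and one C12 linchpin in one flask.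
- Rings: none is formed. Both benzene rings are bought with their 1,3,5-oxygen pattern in place.

Assumption: the target has no stereocentre and no stereogenic double bond, so it is achiral. The "single enantiomer" is the compound itself and no stereocontrol is needed.

**Step 1**
Reactants: 1 3,5-dimethoxybenzaldehyde; 2 3,5-bis(benzyloxy)benzaldehyde; 3 1,12-dibromododecane; 4 hydrazine monohydrate
Product: 9 1-[3,5-bis(benzyloxy)phenyl]-14-(3,5-dimethoxyphenyl)tetradecane, via dimethoxyaryl hydrazone 5 (not isolated), via bis(benzyloxy)aryl hydrazone 6 (not isolated), via dimethoxyaryl tridecyl bromide 7 (not isolated), via bis(benzyloxy)aryl tridecyl bromide 8 (not isolated)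
Conditions: 1 (1.1 equiv), 2 (1.1 equiv), 4 (2.4 equiv), THF, rt, 1 h; Na2SO4, evaporate at rt; then 3 (1.0 equiv), Ni(cod)2 (10 mol %, cod = cycloocta-1,5-diene), PMe3 (20 mol %), K3PO4 (4 equiv), THF, 70 °C, 24 h, Ar; SiO2 (hexane/EtOAc), C18 polish if needed
Reagents that add atoms: none
Why: Proposed new method: condensation with 4 turns each aldehyde carbon into a benzyl-carbanion equivalent (Wolff–Kishner-type hydrazone umpolung), zerovalent nickel inserts into a primary C–Br bond of 3, the N-bound hydrazone is deprotonated by K3PO4, the C–C bond forms at the former carbonyl carbon and base-induced loss of N2 leaves a plain CH2, so two electrophilic carbons are joined tracelessly at each chain end; because 5 and 6 are electronically alike the ends are capped statistically (homo : hetero : homo about 1:2:1, 9 at most 50 %) and the three tetraethers differ by two benzyl groups each; the closest known reaction type is the nickel-catalysed C(sp3)–C(sp3) cross-coupling of aryl aldehyde hydrazones with unactivated alkyl halides, run here twice in one flask with two hydrazones; no stereocentre is formed.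

**Step 2**
Reactants: 9 1-[3,5-bis(benzyloxy)phenyl]-14-(3,5-dimethoxyphenyl)tetradecane
Product: 10 5-[14-(3,5-dimethoxyphenyl)tetradecyl]benzene-1,3-diol
Conditions: H2 (1 atm), 10% Pd/C, EtOAc/EtOH 1:1, rt, 6 h
Reagents that add atoms: none
Why: Catalytic hydrogenolysis of the two aryl benzyl ethers leaves the aryl methyl ethers, the arenes and the alkyl chain untouched at 1 atm and rt, and any carried-over symmetrical tetraether now differs from 10 by two free OH groups and is removed on silica; no stereocentre is involved.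

**Step 3**
Reactants: 10 5-[14-(3,5-dimethoxyphenyl)tetradecyl]benzene-1,3-diol
Product: 11 5-[14-(3-hydroxy-5-methoxyphenyl)tetradecyl]benzene-1,3-diol (target)
Conditions: NaSEt (8 equiv), DMF, 150 °C, 4 h, Ar; then 1 M HCl, EtOAc
Reagents that add atoms: none
Why: Thiolate SN2 O-demethylation (Feutrill–Mirrington type) removes one of the two equivalent OMe groups, after which the new phenoxide makes the aryloxide of the remaining OMe a much poorer leaving group so the reaction stops at the monomethyl ether, while ring B sits as its inert bis-phenoxide; no stereocentre is involved.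

**Compound list**
1 | 3,5-dimethoxybenzaldehyde | COc1cc(C=O)cc(OC)c1 | starting material
2 | 3,5-bis(benzyloxy)benzaldehyde | O=Cc1cc(OCc2ccccc2)cc(OCc2ccccc2)c1 | starting material
3 | 1,12-dibromododecane | BrCCCCCCCCCCCCBr | starting material
4 | hydrazine monohydrate | NN.O | starting material
5 | (E)-(3,5-dimethoxybenzylidene)hydrazine | COc1cc(/C=N/N)cc(OC)c1 | intermediate
6 | (E)-[3,5-bis(benzyloxy)benzylidene]hydrazine | N/N=C/c1cc(OCc2ccccc2)cc(OCc2ccccc2)c1 | intermediate
7 | 1-(13-bromotridecyl)-3,5-dimethoxybenzene | COc1cc(CCCCCCCCCCCCCBr)cc(OC)c1 | intermediate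
8 | 1,3-bis(benzyloxy)-5-(13-bromotridecyl)benzene | BrCCCCCCCCCCCCCc1cc(OCc2ccccc2)cc(OCc2ccccc2)c1 | intermediate
9 | 1-[3,5-bis(benzyloxy)phenyl]-14-(3,5-dimethoxyphenyl)tetradecane | COc1cc(CCCCCCCCCCCCCCc2cc(OCc3ccccc3)cc(OCc3ccccc3)c2)cc(OC)c1 | intermediate
10 | 5-[14-(3,5-dimethoxyphenyl)tetradecyl]benzene-1,3-diol | COc1cc(CCCCCCCCCCCCCCc2cc(O)cc(O)c2)cc(OC)c1 | intermediate
11 | 5-[14-(3-hydroxy-5-methoxyphenyl)tetradecyl]benzene-1,3-diol (achiral) | COc1cc(O)cc(CCCCCCCCCCCCCCc2cc(O)cc(O)c2)c1 | target

**Total step count:** 3. **Longest linear sequence:** 3.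

**Steps most likely to fail**

Step 1 is the riskiest.
- Risks: N-alkylation of the hydrazones by the bromide, azine formation, beta-hydride elimination at the alkylnickel, the statistical ceiling of 50 %, and a close separation of the three tetraethers.
- The fallback sets out from 1 (using 2 and 3 as well) and comes back at 10. It is a stepwise Corey–Seebach acyl-anion route.
- Aldehyde 1 with propane-1,3-dithiol and BF3·OEt2 gives 2-(3,5-dimethoxyphenyl)-1,3-dithiane F1.
- Deprotonation of F1 (n-BuLi, THF, −30 °C) and alkylation with 3 (4 equiv, excess recovered) gives 2-(12-bromododecyl)-2-(3,5-dimethoxyphenyl)-1,3-dithiane F2.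
- Aldehyde 2 is converted in the same way into 2-[3,5-bis(benzyloxy)phenyl]-1,3-dithiane F3.
- F3 is deprotonated and alkylated with F2 to give 2-{12-[2-(3,5-bis(benzyloxy)phenyl)-1,3-dithian-2-yl]dodecyl}-2-(3,5-dimethoxyphenyl)-1,3-dithiane F4.
- Raney Ni in refluxing EtOH then strips both dithianes and both benzyl groups to give 10.

Step 3 is the second risk.
- Risks: stalling because the trisodium salt is poorly soluble, or partial over-demethylation to the tetraol.
- The fallback sets out from 1 and comes back at 11. It fixes the OMe/OH pattern before the coupling, so the endgame is hydrogenolysis only.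
- Aldehyde 1 with NaSEt in DMF (reflux) gives 3-hydroxy-5-methoxybenzaldehyde F5.
- BnBr and K2CO3 in DMF give 3-(benzyloxy)-5-methoxybenzaldehyde F6.
- F6 replaces 1 in the step 1 protocol, together with 2, 3 and 4. It reacts through (E)-[3-(benzyloxy)-5-methoxybenzylidene]hydrazine F7 and 1-(benzyloxy)-3-(13-bromotridecyl)-5-methoxybenzene F8 (alongside 6 and 8).
- The product is 1-[3-(benzyloxy)-5-methoxyphenyl]-14-[3,5-bis(benzyloxy)phenyl]tetradecane F9.
- H2 over 10% Pd/C then gives 11 directly.

Step 2 is the third risk.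
- Risk: poisoning of Pd/C by traces of PMe3, nickel or nitrogen by-products carried over from step 1.
- The fallback sets out from 9 and comes back at 10. It replaces hydrogenolysis with a Lewis-acid dealkylation.
- Conditions are BCl3 (4 equiv) and pentamethylbenzene (6 equiv) as benzyl-cation scavenger, CH2Cl2, −78 °C. These conditions leave simple aryl methyl ethers intact.
- This fallback makes no new compound (entry F0).

**Further compounds**
F1 | step 1 | 2-(3,5-dimethoxyphenyl)-1,3-dithiane | COc1cc(cc(OC)c1)C1SCCCS1
F2 | step 1 | 2-(12-bromododecyl)-2-(3,5-dimethoxyphenyl)-1,3-dithiane | COc1cc(cc(OC)c1)C1(CCCCCCCCCCCCBr)SCCCS1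
F3 | step 1 | 2-[3,5-bis(benzyloxy)phenyl]-1,3-dithiane | C1CSC(SC1)c1cc(OCc2ccccc2)cc(OCc2ccccc2)c1
F4 | step 1 | 2-{12-[2-(3,5-bis(benzyloxy)phenyl)-1,3-dithian-2-yl]dodecyl}-2-(3,5-dimethoxyphenyl)-1,3-dithiane | COc1cc(cc(OC)c1)C1(CCCCCCCCCCCCC2(SCCCS2)c2cc(OCc3ccccc3)cc(OCc3ccccc3)c2)SCCCS1
F5 | step 3 | 3-hydroxy-5-methoxybenzaldehyde | COc1cc(O)cc(C=O)c1
F6 | step 3 | 3-(benzyloxy)-5-methoxybenzaldehyde | COc1cc(C=O)cc(OCc2ccccc2)c1
F7 | step 3 | (E)-[3-(benzyloxy)-5-methoxybenzylidene]hydrazine | COc1cc(/C=N/N)cc(OCc2ccccc2)c1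
F8 | step 3 | 1-(benzyloxy)-3-(13-bromotridecyl)-5-methoxybenzene | COc1cc(CCCCCCCCCCCCCBr)cc(OCc2ccccc2)c1
F9 | step 3 | 1-[3-(benzyloxy)-5-methoxyphenyl]-14-[3,5-bis(benzyloxy)phenyl]tetradecane | COc1cc(CCCCCCCCCCCCCCc2cc(OCc3ccccc3)cc(OCc3ccccc3)c2)cc(OCc2ccccc2)c1
F0 | step 2 | none | none
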